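**Plan**

- Cuts, in retrosynthetic order: C12–C13 (sp3–sp2 coupling of the bicyclic core with a geraniol-derived iodotriene); the C8 carbinol back to a C8 ketone carried as a dioxolane; the second C4 methyl and C5–H back to a 4-methyl enone; last, C9–C10, the bond that closes ring B.
- Enabling feature: ring A (C1–C5, C10) has the pattern of a para-cresol. The C3 oxygen is para to the methyl-bearing C10, the C4 methyl is ortho to oxygen and C5 carries the tether C6–C7–C8–C9, so a 3-substituted 2,4-dimethylphenol can be dearomatised at C10 to make that carbon quaternary.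
- Forward: ring A is bought as an arene, and the tether is built by phosphonate alkylation and olefination. Ring B closes in the key step by attack of C10 on C9 of an allyl unit C9–C11–C12; C8 is kept as an sp3 ketal, because an allyl unit centred on C8 would offer two six-membered closures. Ring A is then reduced and methylated, C8 is converted to the carbinol and the chain is joined last at the C9 vinyl group.
- Stereochemistry: C9 and C10 come from the chiral bisphosphine–palladium catalyst acting on an achiral precursor; C5 from axial protonation in the Li/NH3 reduction; C8 from α-face epoxidation of the 8-methylene group and hydride opening. The three E alkenes come from geraniol, syn carboalumination and SeO2 oxidation.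

Key step: step 12

Remark on numbering: positions follow the target (C1–C10 for the decalin, C3 carbonyl, C4 gem-dimethyl, C8 carbinol, C9 chain-bearing; C11–C22 along the chain from C9); "decalin" is shorthand for the bicyclic core, and β means the face of the C10 methyl.

Remark on the ligand: the sense of induction of the bisphosphine in step 12 cannot be derived from precedent; the ligand enantiomer is chosen to deliver 18 once the first experiment shows the sense.

**Route**

Step 1
Reactants: 1 2,6-dimethylbenzoic acid
Product: 2 2,6-dimethyl-3-nitrobenzoic acid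
Conditions: fuming HNO3, conc. H2SO4, 0 °C
Reagents that add atoms: nitric acid, O[N+](=O)[O-]
Why: Electrophilic aromatic nitration is directed to C3 by both methyl groups (ortho to one, para to the other) and by the meta-directing carboxyl group, and the nitro group then deactivates the ring against a second substitution.

Step 2
Reactants: 2 2,6-dimethyl-3-nitrobenzoic acid
Product: 3 3-amino-2,6-dimethylbenzoic acid
Conditions: H2 (1 atm), 10% Pd/C, MeOH, rt
Reagents that add atoms: none
Why: Catalytic hydrogenation of a nitroarene to the aniline over palladium on carbon leaves the carboxylic acid and the ring untouched.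

Step 3
Reactants: 3 3-amino-2,6-dimethylbenzoic acid
Product: 5 3-hydroxy-2,6-dimethylbenzoic acid, via arenediazonium hydrogensulfate 4 (not isolated)
Conditions: NaNO2, aq. H2SO4, 0 °C; then added to boiling dilute H2SO4
Reagents that add atoms: water, O
Why: Diazotisation of the aniline and thermal hydrolysis of the arenediazonium salt in hot dilute acid (phenol synthesis via a diazonium salt) put the hydroxyl group exactly where the nitro group stood.

Step 4
Reactants: 5 3-hydroxy-2,6-dimethylbenzoic acid
Product: 6 3-(hydroxymethyl)-2,4-dimethylphenol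
Conditions: BH3·THF (3.5 equiv), THF, 0 °C → 65 °C; MeOH, then aqueous work-up
Reagents that add atoms: none
Why: Borane reduces carboxylic acids through an acyloxyborane, a pathway that tolerates the two ortho methyl groups and the free phenol, to give the benzylic alcohol.

Step 5
Reactants: 6 3-(hydroxymethyl)-2,4-dimethylphenol
Product: 7 tert-butyl{3-[(tert-butyldimethylsilyloxy)methyl]-2,4-dimethylphenoxy}dimethylsilane
Conditions: TBSCl (2.4 equiv), imidazole (5 equiv), DMF, rt
Reagents that add atoms: tert-butyldimethylsilyl chloride, CC(C)(C)[Si](C)(C)Cl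
Why: Standard silylation with TBSCl and imidazole protects the phenol for the carbanion steps and turns the benzylic hydroxyl into a group that step 6 can replace directly.

Step 6
Reactants: 7 bis-silyl ether
Product: 8 [3-(bromomethyl)-2,4-dimethylphenoxy](tert-butyl)dimethylsilane
Conditions: Ph3PBr2 (1.2 equiv), CH2Cl2, 0 °C → rt
Reagents that add atoms: triphenylphosphine dibromide, BrP(Br)(c1ccccc1)(c1ccccc1)c1ccccc1
Why: Triphenylphosphine dibromide converts alkyl silyl ethers into bromides through an alkoxyphosphonium ion and SN2 attack of bromide, a path open to the benzylic carbon but not to the aryl silyl ether, which therefore survives.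

Step 7
Reactants: 8 benzylic bromide; 9 dimethyl (2-oxopropyl)phosphonate
Product: 11 dimethyl {4-[3-(tert-butyldimethylsilyloxy)-2,6-dimethylphenyl]-2-oxobutyl}phosphonate, via phosphonate 1,3-dianion 10 (not isolated)
Conditions: 9, NaH (1.2 equiv), THF, 0 °C; n-BuLi (1.15 equiv), 0 °C; then 8, 0 °C → rt
Reagents that add atoms: none
Why: In the 1,3-dianion of a β-ketophosphonate the terminal carbanion is the more basic and nucleophilic site, so alkylation with the benzylic bromide takes place only at the γ-carbon (dianion alkylation), forming C6–C7.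

Step 8
Reactants: 12 allyl methyl carbonate
Product: 14 methyl 2-oxoethyl carbonate, via 1,2,4-trioxolane ozonide 13 (not isolated)
Conditions: O3, CH2Cl2, −78 °C; Me2S, −78 °C → rt; the dried solution is used directly
Reagents that add atoms: ozone, O=[O+][O-]
Why: Ozonolysis with reductive work-up cleaves the terminal alkene to the α-carbonate aldehyde and formaldehyde, and the carbonate is inert to ozone and dimethyl sulfide.

Step 9
Reactants: 11 β-ketophosphonate; 14 methyl 2-oxoethyl carbonate
Product: 15 (2E)-6-[3-(tert-butyldimethylsilyloxy)-2,6-dimethylphenyl]-4-oxohex-2-en-1-yl methyl carbonate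
Conditions: LiCl (1.5 equiv), i-Pr2NEt (1.3 equiv), MeCN, rt
Reagents that add atoms: none
Why: The Horner–Wadsworth–Emmons reaction of a β-ketophosphonate under the mild LiCl/amine conditions gives the (E)-enone and spares the carbonate and the aryl silyl ether.

Step 10
Reactants: 15 enone carbonate
Product: 16 (2E)-3-(2-{2-[3-(tert-butyldimethylsilyloxy)-2,6-dimethylphenyl]ethyl}-1,3-dioxolan-2-yl)prop-2-en-1-yl methyl carbonate
Conditions: 1,2-bis(trimethylsilyloxy)ethane (2 equiv), TMSOTf (5 mol%), CH2Cl2, −78 → −20 °C; pyridine quench
Reagents that add atoms: 1,2-bis(trimethylsilyloxy)ethane, C[Si](C)(C)OCCO[Si](C)(C)C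
Why: Ketalisation with the bis(trimethylsilyl) ether of ethylene glycol and catalytic TMSOTf (Noyori conditions) is aprotic, runs at low temperature and is driven by formation of hexamethyldisiloxane, conditions under which enones give dioxolanes without migration of the double bond; it makes C8 an sp3 carbon with no hydrogen.

Step 11
Reactants: 16 aryl silyl ether
Product: 17 (2E)-3-{2-[2-(3-hydroxy-2,6-dimethylphenyl)ethyl]-1,3-dioxolan-2-yl}prop-2-en-1-yl methyl carbonate
Conditions: TBAF (1.1 equiv), AcOH (1.2 equiv), THF, 0 °C
Reagents that add atoms: none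
Why: Fluoride cleaves the aryl silyl ether within minutes at 0 °C, and the acetic acid buffer keeps the phenoxide from attacking the carbonate.

Step 12
Reactants: 17 phenol with (E)-allylic methyl carbonate
Product: 18 8,8-ethylenedioxy-4,10β-dimethyl-9β-vinyl bicyclic 1,4-dien-3-one (ring A: C1=C2, C3=O, C4=C5; 9α-H; vinyl cis to the C10 methyl)
Conditions: Pd2(dba)3·CHCl3 (2.5 mol%), ANDEN-phenyl bisphosphine [trans-11,12-bis(2-diphenylphosphinobenzamido)-9,10-dihydro-9,10-ethanoanthracene] (7.5 mol%, the enantiomer that gives (9R,10R)-18), CH2Cl2 (0.01 M), rt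
Reagents that add atoms: none
Why: Proposed new method: zerovalent palladium ionises the primary allylic carbonate of 17 to a cationic π-allyl complex of divalent palladium over C9–C11–C12, the leaving group falls apart into carbon dioxide and methoxide, the methoxide deprotonates the phenol, and the para carbon C10 of the phenolate attacks C9 from the face opposite to the metal; the closest known reactions are the palladium- and iridium-catalysed intramolecular asymmetric allylic dearomatisations of para-substituted phenols to spirocyclohexadienones and the base-mediated para-alkylative cyclisations of phenols. Ring B closes in the 6-exo mode, the other two allyl carbons being left as the C9 vinyl group; attack at C12 would need an eight-membered ring and O-allylation a strained meta-bridged ring, and the allyl unit is deliberately not centred on C8, where both termini would close six-membered rings. C9 is set by the bisphosphine, which selects the face of the π-allyl unit after the two faces have equilibrated through the unsubstituted C12 terminus (π–σ–π), so that the achiral precursor converges on one enantiomer. C10 is set relative to C9 in a chair-like transition state in which the allyl unit lies pseudo-equatorial and outside the face of ring A, which places the vinyl group cis to the C10 methyl. The step needs attack through C10 in place of the ortho carbon C4, both being six-membered closures; C10 should win because it carries the larger coefficient of the phenolate and leads to the more stable cross-conjugated dienone, while the C4 methyl prevents an ortho adduct from ending as an aromatic product. The C10 methyl blocks rearomatisation of the product and the C8 dioxolane leaves the allyl unit without β-hydrogen, so that diene formation cannot compete; this selectivity is nevertheless unproven and is the main risk of the route.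

Step 13
Reactants: 18 cross-conjugated dienone
Product: 19 8,8-ethylenedioxy-4,10β-dimethyl-9β-vinyl bicyclic 4-en-3-one
Conditions: [(Ph3P)CuH]6 (0.25 equiv), benzene, H2O (5 equiv), rt
Reagents that add atoms: none
Why: Conjugate reduction with the copper hydride hexamer delivers hydride to the β-carbon of the disubstituted C1=C2 enone arm only, since the tetrasubstituted C4=C5 arm is too hindered and isolated alkenes and ketals do not react with copper hydride.

Step 14
Reactants: 19 4-methyl enone
Product: 21 8,8-ethylenedioxy-4,4,10β-trimethyl-9β-vinyl-5α-decalin-3-one, via lithium enolate 20 (not isolated)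
Conditions: Li (2.5 equiv), NH3(l)/THF, t-BuOH (1.0 equiv), −78 °C; isoprene; MeI (6 equiv), −78 → −33 °C
Reagents that add atoms: iodomethane, CI
Why: Dissolving-metal reduction of the enone gives a C5 carbanion that is protonated axially, trans to the C10 methyl (5α-H), and leaves the regiodefined C3–C4 lithium enolate, which iodomethane alkylates at C4 to complete the gem-dimethyl group (reductive alkylation of an enone).

Step 15
Reactants: 21 keto ketal
Product: 23 3β-hydroxy-4,4,10β-trimethyl-9β-vinyl-5α-decalin-8-one, via hydroxy ketal 22 (not isolated)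
Conditions: NaBH4, MeOH, 0 °C; then 2 M HCl, THF, rt
Reagents that add atoms: water, O
Why: Borohydride attacks the C3 ketone axially from the α face to give the equatorial 3β-alcohol, and subsequent acid hydrolysis of the dioxolane then releases C8 as the only ketone of the molecule, with the C9 vinyl group remaining in its favoured equatorial position next to it.

Step 16
Reactants: 23 hydroxy ketone
Product: 24 4,4,10β-trimethyl-8-methylene-9β-vinyl-5α-decalin-3β-ol
Conditions: Ph3PCH3Br (4 equiv), KOtBu (3.8 equiv), THF, 0 °C → rt
Reagents that add atoms: methyltriphenylphosphonium bromide, C[P+](c1ccccc1)(c1ccccc1)c1ccccc1.[Br-]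
Why: Wittig methylenation with an excess of the unstabilised ylide (one equivalent is held as the C3 alkoxide) converts the C8 ketone, flanked by a methylene and a tertiary carbon, into the exocyclic 8-methylene group.

Step 17
Reactants: 24 diene alcohol
Product: 25 8α-spiro-epoxide of 24 (oxirane oxygen α on C8, oxirane CH2 β; 3β-OH and 9β-vinyl unchanged)
Conditions: mCPBA (1.1 equiv), NaHCO3, CH2Cl2, 0 °C
Reagents that add atoms: 3-chloroperoxybenzoic acid, O=C(OO)c1cccc(Cl)c1
Why: Peracid epoxidation (Prilezhaev reaction) prefers the more electron-rich 1,1-disubstituted alkene over the monosubstituted vinyl group and approaches it from the α face, away from the axial C10 methyl that shields the β face, which places the new C8–O bond α.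

Step 18
Reactants: 25 epoxy alcohol
Product: 26 4,4,8β,10β-tetramethyl-9β-vinyl-5α-decalin-3β,8α-diol
Conditions: LiAlH4 (3 equiv), THF, 0 °C → reflux
Reagents that add atoms: none
Why: Hydride opens the spiro-epoxide by SN2 attack at its primary carbon, which becomes the β-methyl group and leaves the tertiary 8α-alcohol with the configuration of the target.

Step 19
Reactants: 27 geraniol
Product: 28 geranyl bromide [(2E)-1-bromo-3,7-dimethylocta-2,6-diene]
Conditions: PBr3 (0.4 equiv), Et2O, −10 °C
Reagents that add atoms: phosphorus tribromide, BrP(Br)Br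
Why: Phosphorus tribromide converts the primary allylic alcohol into the bromide at low temperature without allylic transposition or loss of the E geometry.

Step 20
Reactants: 28 geranyl bromide
Product: 29 (5E)-6,10-dimethylundeca-5,9-dien-1-yne
Conditions: propyne, n-BuLi (2 equiv per propyne), TMEDA, THF, −78 → 0 °C; then 28, −78 °C → rt; aqueous work-up
Reagents that add atoms: propyne, CC#C
Why: 1,3-Dilithiopropyne reacts at its sp3 carbon with the primary allylic bromide in an SN2 displacement, which after aqueous work-up gives the terminal 1,5-enyne in one operation.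

Step 21
Reactants: 29 enyne
Product: 31 (1E,5E)-1-iodo-2,6,10-trimethylundeca-1,5,9-triene, via alkenylalane 30 (not isolated)
Conditions: AlMe3 (2 equiv), Cp2ZrCl2 (0.25 equiv), CH2Cl2, 0 °C → rt; then I2, THF, −30 → 0 °C
Reagents that add atoms: trimethylaluminium, C[Al](C)C; iodine, II
Why: Zirconium-catalysed carboalumination (Negishi) adds methyl and aluminium syn across the terminal alkyne with methyl on the internal carbon, and iodinolysis of the alkenylalane with retention gives the (E)-iodoalkene that defines the C13=C14 geometry.

Step 22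
Reactants: 31 iodotriene
Product: 32 (2E,6E,10E)-11-iodo-2,6,10-trimethylundeca-2,6,10-trien-1-ol
Conditions: SeO2 (0.3 equiv), t-BuOOH (3 equiv), salicylic acid (0.1 equiv), CH2Cl2, 0 °C → rt
Reagents that add atoms: selenium dioxide (oxygen carrier), O=[Se]=O; tert-butyl hydroperoxide (terminal oxygen source), CC(C)(C)OO
Why: Selenium dioxide allylic oxidation (ene reaction followed by [2,3]-sigmatropic shift) selects the (E)-methyl group of the terminal isopropylidene unit, as is usual for polyprenyl chains, the iodoalkene being deactivated, and so creates the (E)-hydroxymethyl terminus.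

Step 23
Reactants: 32 iodo trienol
Product: 33 tert-butyl{[(2E,6E,10E)-11-iodo-2,6,10-trimethylundeca-2,6,10-trien-1-yl]oxy}dimethylsilane
Conditions: TBSCl (1.2 equiv), imidazole (2.5 equiv), DMF, rt
Reagents that add atoms: tert-butyldimethylsilyl chloride, CC(C)(C)[Si](C)(C)Cl
Why: Silylation of the primary allylic alcohol masks it for the oxidation in step 25.

Step 24
Reactants: 26 vinyl diol; 33 iodotriene silyl ether
Product: 35 3β,8α-diol of the coupled (13E,17E,21E)-triene carrying the terminal OTBS group, via B-alkylborane 34 (not isolated)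
Conditions: 9-BBN dimer (3 equiv B–H), THF, rt → 50 °C; then 33 (1.3 equiv), Pd(dppf)Cl2·CH2Cl2 (5 mol%), AsPh3 (10 mol%), Cs2CO3 (3 equiv), DMF/H2O, rt
Reagents that add atoms: none
Why: 9-BBN adds to the only alkene of 26 with anti-Markovnikov selectivity, the free hydroxyls merely consuming reagent as borinates, and the B-alkyl Suzuki–Miyaura coupling with the iodoalkene forms C12–C13 with retention of the E geometry.

Step 25
Reactants: 35 coupled diol
Product: 36 O-TBS-commipherol (C3 ketone, 8α-OH, terminal OTBS)
Conditions: Dess–Martin periodinane (1.3 equiv), pyridine (3 equiv), CH2Cl2, 0 °C → rt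
Reagents that add atoms: none
Why: The periodinane oxidises the only secondary alcohol to the C3 ketone, while the tertiary alcohol, the silyl ether and the alkenes are inert.

Step 26
Reactants: 36 O-TBS-commipherol
Product: 37 commipherol
Conditions: HF·pyridine, pyridine, THF, 0 °C → rt
Reagents that add atoms: none
Why: Buffered hydrogen fluoride removes the primary silyl ether without touching the tertiary alcohol, the ketone or the trisubstituted alkenes.

**Compound list**

1 | 2,6-dimethylbenzoic acid | Cc1cccc(C)c1C(=O)O | starting material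
2 | 2,6-dimethyl-3-nitrobenzoic acid | Cc1ccc([N+](=O)[O-])c(C)c1C(=O)O | intermediate
3 | 3-amino-2,6-dimethylbenzoic acid | Cc1ccc(N)c(C)c1C(=O)O | intermediate
4 | 3-carboxy-2,4-dimethylbenzenediazonium hydrogensulfate | Cc1ccc([N+]#N)c(C)c1C(=O)O.OS(=O)(=O)[O-] | intermediate (not isolated)
5 | 3-hydroxy-2,6-dimethylbenzoic acid | Cc1ccc(O)c(C)c1C(=O)O | intermediate
6 | 3-(hydroxymethyl)-2,4-dimethylphenol | Cc1ccc(O)c(C)c1CO | intermediate
7 | tert-butyl{3-[(tert-butyldimethylsilyloxy)methyl]-2,4-dimethylphenoxy}dimethylsilane | Cc1ccc(O[Si](C)(C)C(C)(C)C)c(C)c1CO[Si](C)(C)C(C)(C)C | intermediate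
8 | [3-(bromomethyl)-2,4-dimethylphenoxy](tert-butyl)dimethylsilane | Cc1ccc(O[Si](C)(C)C(C)(C)C)c(C)c1CBr | intermediate
9 | dimethyl (2-oxopropyl)phosphonate | CC(=O)CP(=O)(OC)OC | starting material
10 | sodium lithium 1,3-dianion of 9 | [CH2-]C(=O)[CH-]P(=O)(OC)OC.[Na+].[Li+] | intermediate (not isolated)
11 | dimethyl {4-[3-(tert-butyldimethylsilyloxy)-2,6-dimethylphenyl]-2-oxobutyl}phosphonate | Cc1ccc(O[Si](C)(C)C(C)(C)C)c(C)c1CCC(=O)CP(=O)(OC)OC | intermediate
12 | allyl methyl carbonate | C=CCOC(=O)OC | starting material
13 | 3-[(methoxycarbonyloxy)methyl]-1,2,4-trioxolane | COC(=O)OCC1OCOO1 | intermediate (not isolated)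
14 | methyl 2-oxoethyl carbonate | COC(=O)OCC=O | intermediate
15 | (2E)-6-[3-(tert-butyldimethylsilyloxy)-2,6-dimethylphenyl]-4-oxohex-2-en-1-yl methyl carbonate | Cc1ccc(O[Si](C)(C)C(C)(C)C)c(C)c1CCC(=O)/C=C/COC(=O)OC | intermediate
16 | (2E)-3-(2-{2-[3-(tert-butyldimethylsilyloxy)-2,6-dimethylphenyl]ethyl}-1,3-dioxolan-2-yl)prop-2-en-1-yl methyl carbonate | Cc1ccc(O[Si](C)(C)C(C)(C)C)c(C)c1CCC2(OCCO2)/C=C/COC(=O)OC | intermediate
17 | (2E)-3-{2-[2-(3-hydroxy-2,6-dimethylphenyl)ethyl]-1,3-dioxolan-2-yl}prop-2-en-1-yl methyl carbonate | Cc1ccc(O)c(C)c1CCC2(OCCO2)/C=C/COC(=O)OC | intermediate (key-step precursor)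
18 | 8,8-ethylenedioxy-4,10β-dimethyl-9β-vinyl bicyclic 1,4-dien-3-one (9α-H, vinyl cis to C10 methyl) | C=C[C@@H]1[C@@]2(C)C=CC(=O)C(C)=C2CCC13OCCO3 | intermediate (key-step product)
19 | 8,8-ethylenedioxy-4,10β-dimethyl-9β-vinyl bicyclic 4-en-3-one | C=C[C@@H]1[C@@]2(C)CCC(=O)C(C)=C2CCC13OCCO3 | intermediate
20 | lithium C3–C4 enolate of the 5α-H decalin | C=C[C@@H]1[C@@]2(C)CCC([O-])=C(C)[C@@H]2CCC13OCCO3.[Li+] | intermediate (not isolated)
21 | 8,8-ethylenedioxy-4,4,10β-trimethyl-9β-vinyl-5α-decalin-3-one | C=C[C@@H]1[C@@]2(C)CCC(=O)C(C)(C)[C@@H]2CCC13OCCO3 | intermediate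
22 | 8,8-ethylenedioxy-4,4,10β-trimethyl-9β-vinyl-5α-decalin-3β-ol | C=C[C@@H]1[C@@]2(C)CC[C@H](O)C(C)(C)[C@@H]2CCC13OCCO3 | intermediate (not isolated)
23 | 3β-hydroxy-4,4,10β-trimethyl-9β-vinyl-5α-decalin-8-one | C=C[C@@H]1[C@@]2(C)CC[C@H](O)C(C)(C)[C@@H]2CCC1=O | intermediate
24 | 4,4,10β-trimethyl-8-methylene-9β-vinyl-5α-decalin-3β-ol | C=C[C@@H]1[C@@]2(C)CC[C@H](O)C(C)(C)[C@@H]2CCC1=C | intermediate
25 | 8α-spiro-epoxide of 24 (oxygen α) | C=C[C@@H]1[C@@]2(C)CC[C@H](O)C(C)(C)[C@@H]2CC[C@@]13OC3 | intermediate
26 | 4,4,8β,10β-tetramethyl-9β-vinyl-5α-decalin-3β,8α-diol | C=C[C@@H]1[C@@]2(C)CC[C@H](O)C(C)(C)[C@@H]2CC[C@@]1(C)O | intermediate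
27 | geraniol | CC(C)=CCC/C(C)=C/CO | starting material
28 | geranyl bromide | CC(C)=CCC/C(C)=C/CBr | intermediate
29 | (5E)-6,10-dimethylundeca-5,9-dien-1-yne | CC(C)=CCC/C(C)=C/CCC#C | intermediate
30 | dimethyl[(1E,5E)-2,6,10-trimethylundeca-1,5,9-trien-1-yl]alumane | CC(C)=CCC/C(C)=C/CC/C(C)=C/[Al](C)C | intermediate (not isolated)
31 | (1E,5E)-1-iodo-2,6,10-trimethylundeca-1,5,9-triene | CC(C)=CCC/C(C)=C/CC/C(C)=C/I | intermediate
32 | (2E,6E,10E)-11-iodo-2,6,10-trimethylundeca-2,6,10-trien-1-ol | OC/C(C)=C/CC/C(C)=C/CC/C(C)=C/I | intermediate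
33 | tert-butyl{[(2E,6E,10E)-11-iodo-2,6,10-trimethylundeca-2,6,10-trien-1-yl]oxy}dimethylsilane | CC(C)(C)[Si](C)(C)OC/C(C)=C/CC/C(C)=C/CC/C(C)=C/I | intermediate
34 | C12 B-alkyl-9-BBN of 26 with the C3 hydroxyl as 9-BBN borinate | C(C[C@@H]1[C@@]2(C)CC[C@H](OB3C4CCCC3CCC4)C(C)(C)[C@@H]2CC[C@@]1(C)O)B5C6CCCC5CCC6 | intermediate (not isolated)
35 | 3β,8α-diol of the coupled (13E,17E,21E)-triene with terminal OTBS | C/C(=C\CC/C(C)=C/CC/C(C)=C/CC[C@@H]1[C@@]2(C)CC[C@H](O)C(C)(C)[C@@H]2CC[C@@]1(C)O)CO[Si](C)(C)C(C)(C)C | intermediate
36 | O-TBS-commipherol | C/C(=C\CC/C(C)=C/CC/C(C)=C/CC[C@@H]1[C@@]2(C)CCC(=O)C(C)(C)[C@@H]2CC[C@@]1(C)O)CO[Si](C)(C)C(C)(C)C | intermediate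
37 | commipherol (5R,8R,9R,10S; 13E,17E,21E) | C/C(=C\CC/C(C)=C/CC/C(C)=C/CC[C@@H]1[C@@]2(C)CCC(=O)C(C)(C)[C@@H]2CC[C@@]1(C)O)CO | target

**Count and risks**

Total: 26 steps. Longest linear sequence: 20 steps (steps 1–7, 9–18, 24–26); step 8 and steps 19–23 are side branches.

Steps most likely to fail:

1. Step 12 (Proposed new method). What may go wrong: ring closure through the ortho carbon C4, poor discrimination of the allyl or arene face (C9 epimer, low enantiomeric purity), or a cyclisation at the crowded C9 terminus so slow that intermolecular O-allylation takes over. Fallback, a reversal of polarity with known chemistry: it sets out from 16 and comes back at 18. Palladium-catalysed silylation of the allylic carbonate with hexamethyldisilane (Pd2(dba)3·CHCl3, LiCl, DMF, 80 °C) gives the (E)-allyltrimethylsilane F1, and TBAF/AcOH frees the phenol F2. Oxidative dearomatisation with PhI(OAc)2 in (CF3)2CHOH over NaHCO3 at −20 °C makes the arene the electrophile, and the γ-carbon C9 of the allylsilane bonds to the para carbon C10 with loss of silicon (a known hypervalent-iodine dearomatising cyclisation onto an allylsilane). This closes ring B and leaves the C9 vinyl group, giving 18. Without a chiral catalyst 18 is formed as the racemate and is resolved by preparative chromatography on a chiral stationary phase before step 13.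

2. Step 10. What may go wrong: incomplete ketalisation of the conjugated ketone, conjugate addition of the glycol, shift of the double bond, or Lewis-acid ionisation of the allylic carbonate. Fallback, in which the ketal is made on an ynone and the E alkene only afterwards: it sets out from 8 and comes back at 16. The lithium enolate of N-methoxy-N-methylacetamide (LDA, THF, −78 °C) is alkylated with 8 to give the Weinreb amide F3, and the dilithio derivative of prop-2-yn-1-ol adds once to give the hydroxy ynone F4. Ethylene glycol/TsOH (benzene, reflux, water separator) gives the dioxolane F5. NaAlH2(OCH2CH2OMe)2 in THF at 0 °C reduces the propargylic alcohol by trans-hydroalumination to the (E)-allylic alcohol F6, and methyl chloroformate/pyridine then gives 16.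

3. Step 17. What may go wrong: peracid attack on the β face, which would give the wrong configuration at C8 after step 18, or attack on the vinyl group. Fallback, in which water is the nucleophile that sets C8: it sets out from 24 and comes back at 26. NBS in THF/H2O at 0 °C forms the bromonium ion reversibly on the more electron-rich 1,1-disubstituted alkene, and water opens it at the tertiary C8 along the equatorial α trajectory, away from the axial C10 methyl, to give the bromohydrin F7. LiAlH4 in THF then closes F7 to epoxide 25 in the flask and reduces it to 26.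

**Further compounds**

F1 | step 12 | tert-butyl(dimethyl)[2,4-dimethyl-3-(2-{2-[(1E)-3-(trimethylsilyl)prop-1-en-1-yl]-1,3-dioxolan-2-yl}ethyl)phenoxy]silane | Cc1ccc(O[Si](C)(C)C(C)(C)C)c(C)c1CCC2(OCCO2)/C=C/C[Si](C)(C)C
F2 | step 12 | 2,4-dimethyl-3-(2-{2-[(1E)-3-(trimethylsilyl)prop-1-en-1-yl]-1,3-dioxolan-2-yl}ethyl)phenol | Cc1ccc(O)c(C)c1CCC2(OCCO2)/C=C/C[Si](C)(C)C
F3 | step 10 | 3-[3-(tert-butyldimethylsilyloxy)-2,6-dimethylphenyl]-N-methoxy-N-methylpropanamide | Cc1ccc(O[Si](C)(C)C(C)(C)C)c(C)c1CCC(=O)N(C)OC
F4 | step 10 | 6-[3-(tert-butyldimethylsilyloxy)-2,6-dimethylphenyl]-1-hydroxyhex-2-yn-4-one | Cc1ccc(O[Si](C)(C)C(C)(C)C)c(C)c1CCC(=O)C#CCO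
F5 | step 10 | 3-(2-{2-[3-(tert-butyldimethylsilyloxy)-2,6-dimethylphenyl]ethyl}-1,3-dioxolan-2-yl)prop-2-yn-1-ol | Cc1ccc(O[Si](C)(C)C(C)(C)C)c(C)c1CCC2(OCCO2)C#CCO
F6 | step 10 | (2E)-3-(2-{2-[3-(tert-butyldimethylsilyloxy)-2,6-dimethylphenyl]ethyl}-1,3-dioxolan-2-yl)prop-2-en-1-ol | Cc1ccc(O[Si](C)(C)C(C)(C)C)c(C)c1CCC2(OCCO2)/C=C/CO
F7 | step 17 | 8β-(bromomethyl)-4,4,10β-trimethyl-9β-vinyl-5α-decalin-3β,8α-diol | C=C[C@@H]1[C@@]2(C)CC[C@H](O)C(C)(C)[C@@H]2CC[C@@]1(CBr)O
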